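No rate constant is on hand, so read time constants off the runs and count turnovers of the initiator.

| setting | elm | cedar | north-west | north |
|---|---|---|---|---|
| free monomer | 35 mM | 35 mM | 35 mM | 35 mM |
| protic impurity | 14 mM | 68 mM | 17.5 mM | 80.0 mM |
| initiator | 2.7 mol% | 2.7 mol% | 2.7 mol% | 2.7 mol% |
| remark | run made earlier | run made earlier |  |  |
| time |  |  | 2.0 h | 2.0 h |

- elm (time / min: monomer in chains / %, free monomer / %): 8.00: 0.9, 96.7; 15.0: 3.2, 92.6; 25.0: 6.8, 86.7; 30.0: 8.8, 83.9; 40.0: 14.4, 76.2; 50.0: 18.6, 70.3; 60.0: 24.5, 63.3
- cedar (time / min: monomer in chains / %, free monomer / %): 5.00: 0.4, 93.1; 8.00: 1.2, 88.1; 12.0: 1.9, 83.1; 15.0: 2.5, 79.0; 25.0: 5.5, 66.4; 40.0: 10.3, 51.8; 60.0: 15.4, 36.5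

(each reading ± 0.3 percentage points)

- which of the two ends with the longer chains by the average number of monomer units in a chain (chains begun, living or dead) ("neither" if they lie within 10%) (north-west / north / neither)
- average number of monomer units in a chain (chains begun, living or dead) at the end, north-west
- average number of monomer units in a chain (chains begun, living or dead) at the end, north

- the average divides the monomer in chains by the number of chains begun, living and dead together
- what was read earlier has a scatter of 0.3 percentage points, one standard deviation
- the earlier runs do not show the number of chains; that part of a forecast is a guess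

Start from the charge. Each chain begun takes one initiator, so the count stands at most at 0.945 mM in north-west and north alike, and a chain that stops still counts. Objection: this assumes the initiator gets spent, and the curved early readings suggest a slow start.

So extrapolate monomer in chains per minute back to zero time, from the first and third elm readings. With no chains yet to grow, that slope is starts. Dividing the loading by it gives the initiator time constant τ at charged free monomer, 72.1 min. Objection: the first reading is 0.9% against a scatter of 0.3 percentage points, so the slope is weak. Cedar, from its first and fourth readings, gives 73.6 min; keep τ.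

Objection: c_free monomer falls, and the clock slows with it. Take the initiator as pseudo-first-order and replace elapsed time by exposure θ, the time integral of c_free monomer over its charge. First-order loss of free monomer reads 0.00762 min⁻¹ in elm and 0.0168 min⁻¹ in cedar. Linear in c_protic impurity, that gives 0.00822 min⁻¹ for north-west and 0.0188 min⁻¹ for north, hence θ of 76.3 min and 47.6 min.

Turnovers n = θ/τ are then 1.06 and 0.659, spending 65.3% and 48.3% of the initiator. I take the loss extrapolated to zero impurity, 0.00524 min⁻¹, as feeding chains, which on this estimate puts 40.0% and 24.9% in chains. My lengths are 22.7 for north-west and 19.1 for north, a ratio of 1.19.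

The forecast names north-west, with 18 and 9.5, assuming “nearly all the initiator starts chains”; it shares my winner, and my lengths stand higher .

The flask gives north-west, with 24.1 and 14.8.

    living end → dead end (k = 4.95 × 10⁻⁵ s⁻¹)
    free monomer + living end → monomer in chains + living end, rate k2*[living end]*[free monomer] (k = 0.270 M⁻¹ s⁻¹)
    protic impurity + free monomer → quenched substrate (k = 0.00355 M⁻¹ s⁻¹)
    free monomer + initiator → living end + monomer in chains (k = 0.00779 M⁻¹ s⁻¹)

In north, initiation reached the midpoint of its turnover up to the asked time at 0.395 h and quenching at 0.460 h, and at 2.00 h free monomer stood at 10.2% with 46% of the initiator unbound, so 0.511 mM of chains had begun. That is 0.777 turnovers against 0.659, and north-west shows 1.24 against 1.06. In the neighbour flask, north's recipe at 88 mM of free monomer, τ scales to 28.7 min, and the 2.2% left gives θ of 30.8 min, so n is 1.07. That flask shows 1.36 turnovers and ends at 27.7 units per chain begun.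

The data are calculated with made-up constants.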